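The readings were generated by integration for an exercise; scatter was added.

Late in the delta run Q is still falling and E has begun to sag, and two chemists dispute what this same flask holds at 6.0 h.

| setting | delta | flask |
|---|---|---|
| Q | 0.020 M | 0.020 M |
| J | 0.040 M | 0.0400 M |
| remark | the very flask that is asked about, followed so far |  |
| time |  | 6.0 h |
delta run (percent of the Q charged)

| time / min | Q / % | E / % |
|---|---|---|
| 4.00 | 40.1 | 29.4 |
| 12.0 | 32.2 | 30.1 |
| 25.0 | 26.3 | 29.5 |
| 40.0 | 19.3 | 29.6 |
| 50.0 | 17.5 | 28.1 |
| 60.0 | 14.5 | 27.4 |

(scatter of a reading: 0.5 percentage points)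

- amount of Q at 6.0 h, in percent of the Q charged
- amount of E at 6.0 h, in percent of the Q charged
- amount of G at 6.0 h, in percent of the Q charged
- amount of L at 6.0 h, in percent of the Q charged

The first chemist reads the clock: between 12.0 min and 60.0 min the readings of Q give a time constant of 60.2 min, and 6.0 h lies far out on that curve. This view gives the forecast: Q 2 %, E 15 %, G 12 %, L 71 %, with G treated in its own words: “it likely drains similarly”.

The second chemist distrusts the clock, since Q lost 59.9 % of its charge by 4.00 min and then slowed. Taking Q and E to react with the same J, this chemist follows E against Q, so that J drops out. E stays flat near 29.5 % while Q goes from 32.2 % to 26.3 %, through that same value, so E is taken to go on per molecule as fast as Q goes to E. With s, the selectivity, meaning the share of used Q that becomes E, and amounts as fractions of the charge, E = s/(1 − s)·(Q^s − Q).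

At 4.00 min the plain ratio of E to Q used gives a first s of 49.1 %. The rule then returns E of 22.9 %, below the reading. Scaling s by that gap gives 63.0 %, and a second round gives s = 67.4 %. At 25.0 min this gives E of 29.7 % against the reading of 29.5 %. At the forecast's Q the rule gives E of 10.7 %, not the forecast's figure. At that Q the same s puts the G made so far at 31.9 %, and the readings do not show how much of it moves on.

The simulation gives Q 0.847 %, E 6.23 %, G 24.6 %, L 67.8 %.

    Q + J → E + D (k = 0.182 /M/s)
    Q + J → G + D (k = 0.0791 /M/s)
    J + E → L + D (k = 0.181 /M/s)
    J + G → L + D (k = 0.0138 /M/s)
    J ⇌ Z (K = 13.1, k = 0.00686 /s)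
    E → X (k = 1.51 × 10⁻⁶ /s)

Putting this Q back into the rule gives E of 6.54 %. The clock view has its region earlier: the flask holds E of 14.4 % at 3.00 h, close to the forecast's figure. G reacts with J more slowly than E does, with a constant of 0.0138 /M/s against 0.181 /M/s. L reaches 67.8 % through the step from J and E acting together with the falling back of Z to J: the run without that step reaches L of 9.94 %, and the run without the falling back reaches 13.6 %.

In the neighbour flask with 0.010 M of J, Q stands at 56.5 % at 6.0 h, where the rule gives E of 23.9 %. The simulation gives 23.9 %.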